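The runs are calculated on assumed constants.

**Missing material.** Subtract target and starting material from the charge in every run below.

| setting | blue | teal | red | alder | elm | oak |
|---|---|---|---|---|---|---|
| starting material | 0.50 M | 0.25 M | 0.38 M | 0.50 M (fed, over 12 min) | 0.50 M | 0.50 M |
| reagent | 0.95 equiv | 0.95 equiv | 0.95 equiv | 0.950 equiv | 0.950 equiv (fed, over 12 min) | 0.950 equiv |
| base | 0.020 equiv | 0.020 equiv | 0.020 equiv | 0.0200 equiv | 0.0200 equiv | 0.0200 equiv |
| protic impurity | 0.50 M | 0.50 M | 0.50 M | 0.500 M | 0.500 M | 0.500 M |
| remark | run made earlier | run made earlier | run made earlier | all else is in the flask from the start; the feed brings no volume worth counting | all else is in the flask from the start; the feed brings no volume worth counting | everything together at the start |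
| time |  |  |  | 20 min | 20 min | 20 min |

| run | time / min | target / % | starting material / % |
|---|---|---|---|
| blue | 1.50 | 3 | 89 |
| blue | 3.00 | 9 | 79 |
| blue | 5.00 | 20 | 60 |
| blue | 6.00 | 24 | 50 |
| blue | 8.00 | 39 | 35 |
| blue | 10.0 | 47 | 27 |
| blue | 12.0 | 51 | 19 |
| teal | 0.833 | 2 | 93 |
| teal | 2.50 | 2 | 86 |
| teal | 5.00 | 3 | 70 |
| teal | 6.00 | 4 | 70 |
| teal | 10.0 | 12 | 55 |
| teal | 12.0 | 14 | 46 |
| teal | 15.0 | 18 | 36 |
| red | 1.33 | 4 | 89 |
| red | 2.00 | 3 | 90 |
| red | 3.00 | 6 | 83 |
| red | 5.00 | 5 | 68 |
| red | 6.00 | 16 | 65 |
| red | 10.0 | 22 | 42 |
| red | 15.0 | 39 | 25 |

(readings scatter by 2 percentage points)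



- which flask leads in amount of target, in percent of the starting material charged ("all alike" within 1.5 percentage points) (alder / elm / oak / all alike)
- how much target is there at the end, in percent of the starting material charged: alder
- how much target is there at the end, in percent of the starting material charged: elm
- how much target is there at the end, in percent of the starting material charged: oak

In the blue run at 12.0 min, 30.0% had gone elsewhere. I took that gap to be starting material spent one for one with protic impurity. Let a and h be the fractions of starting material and impurity left. With equal charges, dh/dt = −κah, so h = exp(−κe), where e is the area under a against time. The blue readings gave an area of 6.55 min, so κ read 0.0545 min⁻¹. This is the quench constant, a pseudo-first-order constant per unit of a times h.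

Teal, a different run, tested it. Scaled to teal's charges, κ and teal's own area gave a gap of 46.4%, and the readings gave 46.0%.

**Three settings.** With equal charges, target is h − a. Oak repeats the blue recipe, so I carried blue's late decline of 0.161 min⁻¹ on to 20 min and reckoned 61.6% target. In elm the starting material waits for reagent. Quench by itself makes a equal h, so h = 1/(1+κt), or 60.5% at the end of the feed. In alder, a stays under the fed fraction during the feed, so up to the end of the feed e stays under half the feed time and h above 72.1%. I therefore ranked alder above elm. I had no figure for alder's a at 20 min, so this reckoning left oak against alder open.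

**The forecast.** It put oak first, at 66%, above my figure for that flask, with alder at 48% and elm at 44%. Its ground for the feeds was that “both should lag”.

**What came.** At 20 min, oak gave 62.9%, alder 55.8% and elm 42.9%.

    starting material + reagent + released group → target + 2 released group (k = 0.0410 M⁻² s⁻¹)
    starting material + reagent → target + released group (k = 8.20 × 10⁻⁴ M⁻¹ s⁻¹)
    base + released group ⇌ salt, settled at all times (K = 58000 M⁻¹)
    starting material + protic impurity → quenched substrate (k = 0.00180 M⁻¹ s⁻¹)

**More impurity.** The impurity left gives e = −ln(h)/κ: 7.25 min for oak and 10.8 min for elm. The neighbour of oak, charged with 1.2 M of protic impurity, kept 74% of it at 20.0 min. That gives 5.43 min, less than oak. But each fraction of its impurity stood for 2.40 charges of starting material, so quenched substrate reached 61.4% and target 37.1%.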